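The ratio of X charged to G charged in west is 75.0%. I call it the capture ratio: the fraction of the G charge that can become Q if one X makes one Q. Below one, X is the limiting reagent.

the same everywhere: G 0.20 M

| flask | Z | X | remark | time |
|---|---|---|---|---|
| alder | 0.30 M | 0.17 M | run made earlier |  |
| ash | 0.30 M | 1.9 M | run made earlier |  |
| west | 0.300 M | 0.150 M |  | 2.5 min |
| south | 0.300 M | 0.500 M |  | 2.5 min |
| south-west | 0.300 M | 1.50 M |  | 2.5 min |

- alder (time / s: Q / %, G / %): 20.0: 86.7, 7.2; 40.0: 84.6, 7.9; 60.0: 86.2, 8.8; 80.0: 85.1, 9.1; 120: 83.9, 11.0
- ash (time / s: Q / %, G / %): 10.0: 99.5, 0; 25.0: 99.8, 1.3; 50.0: 100.8, 0.2; 80.0: 101.3, 0.1; 120: 101.2, 0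

(standard deviation of a reading: 1 percentage point)

- a reading or a percentage of Q counts all its forms, free or not
- the concentration of Q that is asked is that of its free form alone
- "hardly changes" means that all values lie within two and a half points (for a concentration: within two and a half percent of the largest)

- [Q] (only what is free in solution) at the end for west, south, south-west, in this order
- how the row runs (falls all the way / rises all the way / hardly changes / falls, then rises / rises, then falls)

The alder ratio is 85.0%, and Q reads 86.7% at 20.0 s, a mean rate of 0.0433 s⁻¹ of the G charge. At 120 s Q reads 83.9%, a difference of 2.8 percentage points against a scatter of 1 point on each reading, so I read a level stretch from these readings and no rate of fall. In ash the ratio is 9.50, and Q reads 99.5% at 10.0 s. Both runs already stand level at their first reading, so a mean taken up to that reading reflects the sampling time, and the readings do not show which run is faster.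

I take the rate as proportional to the fraction of X left times the fraction of G left. This is my assumption, and with a large ratio, as in ash, it turns pseudo-first-order. In west, half way to the ratio, the X factor is 0.5 and the G factor 62.5%, so the rate has slowed to 0.312 of its starting value. At the ratio itself the X factor is 0% while the G factor is still 25.0%, so X sets where the rate dies. The time allowed, 150 s, is longer than the 20.0 s of alder's first reading. I therefore commit to Q, free or not, at 75.0% of the G charge in west. In south and south-west, with ratios of 2.50 and 7.50, I commit to 100%. The readings count both forms, so they do not tell me how much of that Q is free.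

The forecast gives 0.125 M, 0.197 M and 0.2 M, a row that rises all the way, from runs that “read as fast, X-limited capture”.

The flask gives 0.0120 M, 0.0120 M and 0.0120 M, so the row hardly changes.

    G + Z ⇌ E + J, settled at all times (K = 2.11)
    X + J → Q (k = 24.4 M⁻¹ s⁻¹)
    Z → D (k = 0.0127 s⁻¹)
    L ⇌ Q, rate k4*(cs4 - [Q]) while solid is left; crystals form when [Q] > cs4 (solubility = 12.0 mM, k = 1.06 s⁻¹)

In west the free Q is 6.00% of the G charge, while L, counted in Q, holds 69.0% of that charge at 2.50 min. The capture ratio 75.0% stands beside west's Q of 75.0%, free and L together. In south the ratio of 2.50 leaves 60.0% of the X charge once G is captured, and south holds X at 60.0% and L at 94.0%.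

Readings and results are simulated for an exercise; noise was put on by code.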